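**Retrosynthetic overview**

1. The ester and side chain come last: the C12–C13 bond is made by B-alkyl Suzuki coupling of the C9-vinyl decalin 25 with the (Z)-iodobutenediol unit 29, followed by acylation and desilylation.
2. Enabling feature: on ring B (C5–C10) the C5 methyl (C19) and the C8 methyl (C17) are 1,4-cis. Joining C19 to C17 turns ring B into a bicyclo[2.2.2]octanone (17), which is reopened later by α-hydroxylation, glycol cleavage and double Wolff–Kishner reduction.
3. Key disconnection: C5–C6 and C7–C8 by Diels–Alder reaction of phenyl vinyl sulfone (ethylene equivalent) with the homoannular diene C5=C19(OSi)–C17=C8 of trienol ether 13. The C3=C4 alkene next to C5 is what lets the cross-conjugated dienone 12 supply this diene by vinylogous enolisation.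
4. Dienone 12 comes from benzoic acid by Birch reductive methylation (dearomatisation; the six arene carbons become C5, C10, C9, C8, C17 and C19), oxidation to dienone 6, a desymmetrising Cu-catalysed conjugate addition of a Grignard reagent (sets C9 and C10) and aldol condensation.
5. Ring order: arene-derived carbocycle (C5–C19–C17–C8–C9–C10), then ring A (aldol), then ring B (key step); the first ring is finally cleaved to leave the two methyl groups.

Key step: step 9

Remark: atoms are named by clerodane numbering (C1–C10 decalin, C11–C16 side chain, C17/C18/C19/C20 = methyl carbons on C8/C4/C5/C9) and the acyl group is read as icosanoyl. CIP descriptors change along the route only through priority changes, and the expected major epimers are drawn for centres that are destroyed later (C7 in 15/16, the carbinol carbons in 19/20).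

**Route**

Step 1
Reactants: 1 benzoic acid
Product: 3 1-methylcyclohexa-2,5-diene-1-carboxylic acid, via dilithium cyclohexadienide carboxylate 2 (not isolated)
Conditions: Li, NH3(l)/THF, −78 °C; MeI, −78 °C → rt; aq. HCl
Reagents that add atoms: iodomethane, CI
Why: Birch reductive alkylation: reduction of the benzoate gives dianion 2, whose ipso carbanion is C-methylated, so the arene is dearomatised to a symmetric 1,4-diene in which the future C9 is already quaternary (no stereocentre yet).

Step 2
Reactants: 3 1-methylcyclohexa-2,5-diene-1-carboxylic acid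
Product: 4 (1-methylcyclohexa-2,5-dien-1-yl)methanol
Conditions: LiAlH4, THF, 0 °C → rt
Reagents that add atoms: none
Why: Hydride reduction of the carboxylic acid to the neopentyl alcohol (future C11); the isolated alkenes are inert to LiAlH4.

Step 3
Reactants: 4 (1-methylcyclohexa-2,5-dien-1-yl)methanol
Product: 5 tert-butyl[(1-methylcyclohexa-2,5-dien-1-yl)methoxy]diphenylsilane
Conditions: TBDPSCl, imidazole, DMF, rt
Reagents that add atoms: tert-butyl(chloro)diphenylsilane, CC(C)(C)[Si](Cl)(c1ccccc1)c1ccccc1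
Why: Standard silylation of a primary alcohol; the acid- and oxidant-stable TBDPS ether also makes the C11 arm clearly the larger of the two groups on C9.

Step 4
Reactants: 5 tert-butyl[(1-methylcyclohexa-2,5-dien-1-yl)methoxy]diphenylsilane
Product: 6 4-{[tert-butyl(diphenyl)silyl]oxymethyl}-4-methylcyclohexa-2,5-dien-1-one
Conditions: PDC (20 mol %), t-BuOOH, Celite, benzene, rt
Reagents that add atoms: tert-butyl hydroperoxide, CC(C)(C)OO
Why: Chromium-catalysed hydroperoxide oxidation of the doubly allylic CH2 of a 3,3-disubstituted cyclohexa-1,4-diene to the cross-conjugated dienone (allylic oxidation), aromatisation being blocked by the quaternary carbon.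

Step 5
Reactants: 7 2-(3-bromopropyl)-2-methyl-1,3-dioxolane
Product: 8 [3-(2-methyl-1,3-dioxolan-2-yl)propyl]magnesium bromide (used as a titrated diethyl ether solution)
Conditions: Mg turnings (activated with a crystal of I2), Et2O, rt → gentle reflux; titration
Reagents that add atoms: magnesium, [Mg]
Why: Grignard formation by insertion of magnesium into the primary C–Br bond; the ketal is inert and too remote from the C–Mg bond to fragment, and the bromide counter-ion is the one that suits the chiral copper catalyst of step 6.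

Step 6
Reactants: 6 4-{[tert-butyl(diphenyl)silyl]oxymethyl}-4-methylcyclohexa-2,5-dien-1-one, 8 [3-(2-methyl-1,3-dioxolan-2-yl)propyl]magnesium bromide
Product: 10 (4R,5S)-4-{[tert-butyl(diphenyl)silyl]oxymethyl}-4-methyl-5-[3-(2-methyl-1,3-dioxolan-2-yl)propyl]cyclohex-2-en-1-one, via bromomagnesium dienolate 9 (not isolated)
Conditions: 8 (1.2 equiv, slow addition), CuCl (5 mol %), Taniaphos-type ferrocenyl diphosphine (6 mol %; the enantiomer that leads to 5S), Et2O, −60 °C; aq. NH4Cl
Reagents that add atoms: none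
Why: Copper/ferrocenyl-diphosphine-catalysed enantioselective conjugate addition of a Grignard reagent that desymmetrises the 4,4-disubstituted cyclohexadienone: the chiral alkylcopper species fixes the face at the β-carbon (C10) and, because the alkyl group enters anti to the larger CH2OTBDPS arm, only the enantiotopic alkene on which that face is cis to the C9 methyl reacts, which sets C9; the adduct rests as dienolate 9 until work-up, so the second alkene is not attacked, and slow addition at low temperature should suppress uncatalysed 1,2-addition.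

Step 7
Reactants: 10 (4R,5S)-4-{[tert-butyl(diphenyl)silyl]oxymethyl}-4-methyl-5-[3-(2-methyl-1,3-dioxolan-2-yl)propyl]cyclohex-2-en-1-one
Product: 12 (4S,4aR)-4-{[tert-butyl(diphenyl)silyl]oxymethyl}-4,8-dimethyl-4a,5,6,7-tetrahydronaphthalen-1(4H)-one, via 1,7-diketone 11 (not isolated)
Conditions: 1 M HCl, THF, rt; then p-TsOH·H2O (cat.), benzene, reflux (Dean–Stark)
Reagents that add atoms: none
Why: Ketal hydrolysis gives diketone 11, whose acid-catalysed intramolecular aldol condensation (C5 enol onto the C4 ketone, 6-(enolexo)-exo-trig, then dehydration) closes ring A as the conjugated C4=C5 enone; C9 and C10 cannot enolise and stay fixed.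

Step 8
Reactants: 12 (4S,4aR)-4-{[tert-butyl(diphenyl)silyl]oxymethyl}-4,8-dimethyl-4a,5,6,7-tetrahydronaphthalen-1(4H)-one
Product: 13 tert-butyl{[(4S,4aR)-4-{[tert-butyl(diphenyl)silyl]oxymethyl}-4,8-dimethyl-4,4a,5,6-tetrahydronaphthalen-1-yl]oxy}dimethylsilane
Conditions: TBSOTf, Et3N, CH2Cl2, 0 °C → rt; filtration through basic alumina
Reagents that add atoms: tert-butyldimethylsilyl trifluoromethanesulfonate, CC(C)(C)[Si](C)(C)OS(=O)(=O)C(F)(F)F
Why: Soft enolisation: O-silylation of the cross-conjugated dienone and γ-deprotonation at ring carbon C3 (there is no α′-hydrogen) should give the fully conjugated trienol silyl ether C3=C4–C5=C19(OTBS)–C17=C8.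

Step 9
Reactants: 13 tert-butyl{[(4S,4aR)-4-{[tert-butyl(diphenyl)silyl]oxymethyl}-4,8-dimethyl-4,4a,5,6-tetrahydronaphthalen-1-yl]oxy}dimethylsilane, 14 phenyl vinyl sulfone
Product: 16 11-(tert-butyldiphenylsilyloxy)-7-(phenylsulfonyl)-17,19-cyclo-12,13,14,15,16-pentanorclerod-3-en-19-one, via silyl enol ether cycloadduct 15 (not isolated)
Conditions: 14 (3 equiv), BHT (cat.), toluene, 100 °C, sealed tube; then 1 M HCl, THF, rt
Reagents that add atoms: none
Why: Thermal, concerted but asynchronous normal-demand [4+2] cycloaddition: the only s-cis diene of 13 is the homoannular 2-silyloxydiene C5=C19(OTBS)–C17=C8 (the C3=C4–C5=C19 unit is locked s-trans), and its most nucleophilic terminus C5 bonds to the CH2 end of the vinyl sulfone while C8 bonds to the sulfonyl-bearing carbon, so the C5–C6 and C7–C8 bonds form in one operation. The closest known reaction type is the Diels–Alder reaction of 2-silyloxycyclohexa-1,3-dienes with phenyl vinyl sulfone as an ethylene equivalent, which gives bicyclo[2.2.2]octanones after hydrolysis. Ring B (C5–C6–C7–C8–C9–C10) is closed as the new two-carbon bridge of the bicyclo[2.2.2]octene, both bonds being delivered suprafacially to one face of the diene across the existing C5–C10–C9–C8 edge. The new stereocentres C5 (quaternary) and C8 follow from the face of attack, which C9 and C10 control: ring A holds C1 pseudo-equatorial, so the C9 methyl (C20) is pseudo-axial and shields its face at C8, and the sulfone should add from the face of the axial H-10, placing the C19–C17 bridge (the future 5- and 8-methyl groups) cis to C20; the endo sulfone centre at C7 is removed in step 10. The selectivities needed are site selectivity (secured by the s-trans lock of the other diene unit), π-facial selectivity (secured by the conformational lock just described) and regiochemistry, which the enol ether polarisation sets but which is irrelevant after desulfonylation. The C3=C4 double bond of 13 is left as the ring-A alkene of the target, and mild acid hydrolyses enol ether 15 to ketone 16 without touching the TBDPS ether.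

Step 10
Reactants: 16 11-(tert-butyldiphenylsilyloxy)-7-(phenylsulfonyl)-17,19-cyclo-12,13,14,15,16-pentanorclerod-3-en-19-one
Product: 17 11-(tert-butyldiphenylsilyloxy)-17,19-cyclo-12,13,14,15,16-pentanorclerod-3-en-19-one
Conditions: 6% Na(Hg), Na2HPO4, MeOH/THF, −20 °C
Reagents that add atoms: none
Why: Reductive desulfonylation by electron transfer from sodium amalgam in buffered methanol removes the activating group, so the vinyl sulfone has served as an ethylene equivalent; the C7 stereocentre disappears.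

Step 11
Reactants: 17 11-(tert-butyldiphenylsilyloxy)-17,19-cyclo-12,13,14,15,16-pentanorclerod-3-en-19-one
Product: 19 11-(tert-butyldiphenylsilyloxy)-17-hydroxy-17,19-cyclo-12,13,14,15,16-pentanorclerod-3-en-19-one, via potassium enolate 18 (not isolated)
Conditions: KHMDS, THF, −78 °C; (±)-3-phenyl-2-(phenylsulfonyl)oxaziridine, −78 °C; aq. NH4Cl
Reagents that add atoms: 3-phenyl-2-(phenylsulfonyl)oxaziridine, O=S(=O)(N1OC1c1ccccc1)c1ccccc1
Why: Davis oxidation of the enolate, which can form only toward C17 because C5 is quaternary; the oxaziridine should approach C17 from the side of the C6–C7 bridge, the other side being covered by C20 and C1 (the configuration of this carbinol is of no consequence).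

Step 12
Reactants: 19 11-(tert-butyldiphenylsilyloxy)-17-hydroxy-17,19-cyclo-12,13,14,15,16-pentanorclerod-3-en-19-one
Product: 20 11-(tert-butyldiphenylsilyloxy)-17,19-cyclo-12,13,14,15,16-pentanorclerod-3-ene-17,19-diol
Conditions: LiAlH4, THF, 0 °C
Reagents that add atoms: none
Why: Hydride reduction of the hindered ketone from the open C6–C7 side should give mainly the trans-diol; either diol isomer serves in step 13.

Step 13
Reactants: 20 11-(tert-butyldiphenylsilyloxy)-17,19-cyclo-12,13,14,15,16-pentanorclerod-3-ene-17,19-diol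
Product: 21 11-(tert-butyldiphenylsilyloxy)-12,13,14,15,16-pentanorclerod-3-ene-17,19-dial
Conditions: Pb(OAc)4, pyridine, CH2Cl2, 0 °C → rt
Reagents that add atoms: none
Why: Criegee glycol cleavage with lead tetraacetate, which unlike periodate does not depend on a cyclic diester and therefore also fragments a rigid trans-diol, opens the arene-derived ring and leaves C19 and C17 as cis formyl groups on C5 and C8.

Step 14
Reactants: 21 11-(tert-butyldiphenylsilyloxy)-12,13,14,15,16-pentanorclerod-3-ene-17,19-dial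
Product: 23 [(1S,2R,4aR,8aS)-1,2,4a,5-tetramethyl-1,2,3,4,4a,7,8,8a-octahydronaphthalen-1-yl]methanol, via bis-hydrazone 22 (not isolated)
Conditions: N2H4·H2O, diethylene glycol, 130 °C; then KOH, 200 °C; aqueous work-up
Reagents that add atoms: none
Why: Huang–Minlon Wolff–Kishner reduction of bis-hydrazone 22 turns both formyl groups into the C19 and C17 methyl groups while the hot alkali also cleaves the silyl ether; C8 is the only epimerisable centre and its substituent is already equatorial.

Step 15
Reactants: 23 [(1S,2R,4aR,8aS)-1,2,4a,5-tetramethyl-1,2,3,4,4a,7,8,8a-octahydronaphthalen-1-yl]methanol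
Product: 24 (1S,2R,4aR,8aS)-1,2,4a,5-tetramethyl-1,2,3,4,4a,7,8,8a-octahydronaphthalene-1-carbaldehyde
Conditions: Dess–Martin periodinane, CH2Cl2, rt
Reagents that add atoms: none
Why: Dess–Martin oxidation of the neopentyl primary alcohol to a non-enolisable aldehyde; the trisubstituted alkene is inert.

Step 16
Reactants: 24 (1S,2R,4aR,8aS)-1,2,4a,5-tetramethyl-1,2,3,4,4a,7,8,8a-octahydronaphthalene-1-carbaldehyde
Product: 25 (1S,2R,4aR,8aR)-1-ethenyl-1,2,4a,5-tetramethyl-1,2,3,4,4a,7,8,8a-octahydronaphthalene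
Conditions: Ph3PCH3Br, KOtBu, THF, 0 °C → reflux
Reagents that add atoms: methyltriphenylphosphonium bromide, C[P+](c1ccccc1)(c1ccccc1)c1ccccc1.[Br-]
Why: Wittig methylenation of the hindered, non-enolisable aldehyde installs C12 as a vinyl group.

Step 17
Reactants: 26 but-2-yne-1,4-diol
Product: 27 4-[(tert-butyldimethylsilyl)oxy]but-2-yn-1-ol
Conditions: NaH (1.0 equiv), THF, 0 °C; TBSCl
Reagents that add atoms: tert-butyl(chloro)dimethylsilane, CC(C)(C)[Si](C)(C)Cl
Why: Monosilylation of the symmetrical diol through its mono-sodium alkoxide.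

Step 18
Reactants: 27 4-[(tert-butyldimethylsilyl)oxy]but-2-yn-1-ol
Product: 29 (Z)-4-[(tert-butyldimethylsilyl)oxy]-3-iodobut-2-en-1-ol, via cyclic alkenylaluminate 28 (not isolated)
Conditions: Red-Al, THF, 0 °C; then I2, −78 °C → 0 °C
Reagents that add atoms: iodine, II
Why: Hydroxyl-directed trans-hydroalumination of the propargylic alcohol (hydride to C14, aluminium to C13 in the five-membered aluminate 28) and iodination with retention give the (Z)-3-iodoallylic alcohol, which fixes the C13=C14 geometry of the target.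

Step 19
Reactants: 25 (1S,2R,4aR,8aR)-1-ethenyl-1,2,4a,5-tetramethyl-1,2,3,4,4a,7,8,8a-octahydronaphthalene, 29 (Z)-4-[(tert-butyldimethylsilyl)oxy]-3-iodobut-2-en-1-ol
Product: 31 (E)-3-{[(tert-butyldimethylsilyl)oxy]methyl}-5-[(1S,2R,4aR,8aR)-1,2,4a,5-tetramethyl-1,2,3,4,4a,7,8,8a-octahydronaphthalen-1-yl]pent-2-en-1-ol, via B-alkyl-9-BBN 30 (not isolated)
Conditions: 9-BBN-H, THF, rt → 50 °C; then 29, Pd(dppf)Cl2 (5 mol %), AsPh3, Cs2CO3, DMF/H2O, rt
Reagents that add atoms: none
Why: B-alkyl Suzuki–Miyaura coupling: 9-BBN hydroborates only the monosubstituted vinyl group (anti-Markovnikov) and the alkylborane couples with the vinyl iodide with retention of alkene geometry, forming the C12–C13 bond.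

Step 20
Reactants: 31 (E)-3-{[(tert-butyldimethylsilyl)oxy]methyl}-5-[(1S,2R,4aR,8aR)-1,2,4a,5-tetramethyl-1,2,3,4,4a,7,8,8a-octahydronaphthalen-1-yl]pent-2-en-1-ol, 32 icosanoyl chloride
Product: 33 (E)-3-{[(tert-butyldimethylsilyl)oxy]methyl}-5-[(1S,2R,4aR,8aR)-1,2,4a,5-tetramethyl-1,2,3,4,4a,7,8,8a-octahydronaphthalen-1-yl]pent-2-en-1-yl icosanoate
Conditions: pyridine, DMAP (cat.), CH2Cl2, 0 °C → rt
Reagents that add atoms: none
Why: DMAP-catalysed acylation of the only free (primary allylic, C15) hydroxyl group.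

Step 21
Reactants: 33 (E)-3-{[(tert-butyldimethylsilyl)oxy]methyl}-5-[(1S,2R,4aR,8aR)-1,2,4a,5-tetramethyl-1,2,3,4,4a,7,8,8a-octahydronaphthalen-1-yl]pent-2-en-1-yl icosanoate
Product: 34 (E)-3-(hydroxymethyl)-5-[(1S,2R,4aR,8aR)-1,2,4a,5-tetramethyl-1,2,3,4,4a,7,8,8a-octahydronaphthalen-1-yl]pent-2-en-1-yl icosanoate (CNP0168335.1)
Conditions: HF·pyridine, pyridine/THF, 0 °C → rt
Reagents that add atoms: none
Why: Buffered fluoride cleavage of the primary TBS ether; acyl migration is not possible because the two oxygenated carbons are trans across the alkene.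

**Compound list**

1 | benzoic acid | OC(=O)c1ccccc1 | starting material
2 | dilithium cyclohexadienide carboxylate (not isolated) | [Li+].[Li+].[O-]C(=O)[C-]1C=CCC=C1 | intermediate
3 | 1-methylcyclohexa-2,5-diene-1-carboxylic acid | OC(=O)C1(C)C=CCC=C1 | intermediate
4 | (1-methylcyclohexa-2,5-dien-1-yl)methanol | OCC1(C)C=CCC=C1 | intermediate
5 | tert-butyl[(1-methylcyclohexa-2,5-dien-1-yl)methoxy]diphenylsilane | CC(C)(C)[Si](c1ccccc1)(c1ccccc1)OCC1(C)C=CCC=C1 | intermediate
6 | 4-{[tert-butyl(diphenyl)silyl]oxymethyl}-4-methylcyclohexa-2,5-dien-1-one | CC(C)(C)[Si](c1ccccc1)(c1ccccc1)OCC1(C)C=CC(=O)C=C1 | intermediate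
7 | 2-(3-bromopropyl)-2-methyl-1,3-dioxolane | CC1(CCCBr)OCCO1 | starting material
8 | [3-(2-methyl-1,3-dioxolan-2-yl)propyl]magnesium bromide | CC1(CCC[Mg]Br)OCCO1 | intermediate
9 | bromomagnesium dienolate of 10 (O–C1=C6; not isolated) | CC(C)(C)[Si](c1ccccc1)(c1ccccc1)OC[C@@]1(C)C=CC(O[Mg]Br)=C[C@@H]1CCCC2(C)OCCO2 | intermediate
10 | (4R,5S)-4-{[tert-butyl(diphenyl)silyl]oxymethyl}-4-methyl-5-[3-(2-methyl-1,3-dioxolan-2-yl)propyl]cyclohex-2-en-1-one | CC(C)(C)[Si](c1ccccc1)(c1ccccc1)OC[C@@]1(C)C=CC(=O)C[C@@H]1CCCC2(C)OCCO2 | intermediate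
11 | (4R,5S)-4-{[tert-butyl(diphenyl)silyl]oxymethyl}-4-methyl-5-(4-oxopentyl)cyclohex-2-en-1-one (not isolated) | CC(C)(C)[Si](c1ccccc1)(c1ccccc1)OC[C@@]1(C)C=CC(=O)C[C@@H]1CCCC(C)=O | intermediate
12 | (4S,4aR)-4-{[tert-butyl(diphenyl)silyl]oxymethyl}-4,8-dimethyl-4a,5,6,7-tetrahydronaphthalen-1(4H)-one | CC(C)(C)[Si](c1ccccc1)(c1ccccc1)OC[C@@]1(C)C=CC(=O)C2=C(C)CCC[C@H]12 | intermediate
13 | tert-butyl{[(4S,4aR)-4-{[tert-butyl(diphenyl)silyl]oxymethyl}-4,8-dimethyl-4,4a,5,6-tetrahydronaphthalen-1-yl]oxy}dimethylsilane | CC(C)(C)[Si](c1ccccc1)(c1ccccc1)OC[C@@]1(C)C=CC(O[Si](C)(C)C(C)(C)C)=C2C(C)=CCC[C@H]12 | intermediate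
14 | phenyl vinyl sulfone | C=CS(=O)(=O)c1ccccc1 | starting material
15 | 19-(tert-butyldimethylsilyloxy)-11-(tert-butyldiphenylsilyloxy)-7-(phenylsulfonyl)-17,19-cyclo-12,13,14,15,16-pentanorcleroda-3,17(19)-diene, endo sulfone (not isolated) | CC(C)(C)[Si](c1ccccc1)(c1ccccc1)OC[C@@]1(C)[C@H]3[C@H](S(=O)(=O)c4ccccc4)C[C@@]2(C(O[Si](C)(C)C(C)(C)C)=C3)C(C)=CCC[C@H]12 | intermediate
16 | 11-(tert-butyldiphenylsilyloxy)-7-(phenylsulfonyl)-17,19-cyclo-12,13,14,15,16-pentanorclerod-3-en-19-one (C5, C8, C9, C10 as in the target) | CC(C)(C)[Si](c1ccccc1)(c1ccccc1)OC[C@@]1(C)[C@H]3[C@H](S(=O)(=O)c4ccccc4)C[C@@]2(C(=O)C3)C(C)=CCC[C@H]12 | intermediate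
17 | 11-(tert-butyldiphenylsilyloxy)-17,19-cyclo-12,13,14,15,16-pentanorclerod-3-en-19-one | CC(C)(C)[Si](c1ccccc1)(c1ccccc1)OC[C@@]1(C)[C@H]3CC[C@@]2(C(=O)C3)C(C)=CCC[C@H]12 | intermediate
18 | potassium enolate of 17 (C17=C19–O−; not isolated) | CC(C)(C)[Si](c1ccccc1)(c1ccccc1)OC[C@@]1(C)[C@H]3CC[C@@]2(C([O-])=C3)C(C)=CCC[C@H]12.[K+] | intermediate
19 | 11-(tert-butyldiphenylsilyloxy)-17-hydroxy-17,19-cyclo-12,13,14,15,16-pentanorclerod-3-en-19-one (OH toward the C6–C7 bridge) | CC(C)(C)[Si](c1ccccc1)(c1ccccc1)OC[C@@]1(C)[C@H]3CC[C@@]2(C(=O)[C@@H]3O)C(C)=CCC[C@H]12 | intermediate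
20 | 11-(tert-butyldiphenylsilyloxy)-17,19-cyclo-12,13,14,15,16-pentanorclerod-3-ene-17,19-diol (trans-diol) | CC(C)(C)[Si](c1ccccc1)(c1ccccc1)OC[C@@]1(C)[C@H]3CC[C@@]2([C@@H](O)[C@@H]3O)C(C)=CCC[C@H]12 | intermediate
21 | 11-(tert-butyldiphenylsilyloxy)-12,13,14,15,16-pentanorclerod-3-ene-17,19-dial | CC(C)(C)[Si](c1ccccc1)(c1ccccc1)OC[C@@]1(C)[C@H](C=O)CC[C@@]2(C=O)C(C)=CCC[C@H]12 | intermediate
22 | bis-hydrazone of 21 (not isolated) | CC(C)(C)[Si](c1ccccc1)(c1ccccc1)OC[C@@]1(C)[C@H](C=NN)CC[C@@]2(C=NN)C(C)=CCC[C@H]12 | intermediate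
23 | [(1S,2R,4aR,8aS)-1,2,4a,5-tetramethyl-1,2,3,4,4a,7,8,8a-octahydronaphthalen-1-yl]methanol | OC[C@@]1(C)[C@H](C)CC[C@@]2(C)C(C)=CCC[C@H]12 | intermediate
24 | (1S,2R,4aR,8aS)-1,2,4a,5-tetramethyl-1,2,3,4,4a,7,8,8a-octahydronaphthalene-1-carbaldehyde | O=C[C@@]1(C)[C@H](C)CC[C@@]2(C)C(C)=CCC[C@H]12 | intermediate
25 | (1S,2R,4aR,8aR)-1-ethenyl-1,2,4a,5-tetramethyl-1,2,3,4,4a,7,8,8a-octahydronaphthalene | C=C[C@@]1(C)[C@H](C)CC[C@@]2(C)C(C)=CCC[C@H]12 | intermediate
26 | but-2-yne-1,4-diol | OCC#CCO | starting material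
27 | 4-[(tert-butyldimethylsilyl)oxy]but-2-yn-1-ol | OCC#CCO[Si](C)(C)C(C)(C)C | intermediate
28 | sodium cyclic alkenylaluminate from 27 and Red-Al (not isolated) | [Na+].COCCO[Al-]1(OCCOC)OCC=C1CO[Si](C)(C)C(C)(C)C | intermediate
29 | (Z)-4-[(tert-butyldimethylsilyl)oxy]-3-iodobut-2-en-1-ol | OC/C=C(/CO[Si](C)(C)C(C)(C)C)I | intermediate
30 | 9-{2-[(1S,2R,4aR,8aR)-1,2,4a,5-tetramethyl-1,2,3,4,4a,7,8,8a-octahydronaphthalen-1-yl]ethyl}-9-borabicyclo[3.3.1]nonane (not isolated) | C(C[C@@]1(C)[C@H](C)CC[C@@]2(C)C(C)=CCC[C@H]12)B1C2CCCC1CCC2 | intermediate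
31 | (E)-3-{[(tert-butyldimethylsilyl)oxy]methyl}-5-[(1S,2R,4aR,8aR)-1,2,4a,5-tetramethyl-1,2,3,4,4a,7,8,8a-octahydronaphthalen-1-yl]pent-2-en-1-ol | OC/C=C(/CO[Si](C)(C)C(C)(C)C)CC[C@@]1(C)[C@H](C)CC[C@@]2(C)C(C)=CCC[C@H]12 | intermediate
32 | icosanoyl chloride | CCCCCCCCCCCCCCCCCCCC(=O)Cl | starting material
33 | (E)-3-{[(tert-butyldimethylsilyl)oxy]methyl}-5-[(1S,2R,4aR,8aR)-1,2,4a,5-tetramethyl-1,2,3,4,4a,7,8,8a-octahydronaphthalen-1-yl]pent-2-en-1-yl icosanoate | CCCCCCCCCCCCCCCCCCCC(=O)OC/C=C(/CO[Si](C)(C)C(C)(C)C)CC[C@@]1(C)[C@H](C)CC[C@@]2(C)C(C)=CCC[C@H]12 | intermediate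
34 | (E)-3-(hydroxymethyl)-5-[(1S,2R,4aR,8aR)-1,2,4a,5-tetramethyl-1,2,3,4,4a,7,8,8a-octahydronaphthalen-1-yl]pent-2-en-1-yl icosanoate | CCCCCCCCCCCCCCCCCCCC(=O)OC/C=C(/CO)CC[C@@]1(C)[C@H](C)CC[C@@]2(C)C(C)=CCC[C@H]12 | target

**Step count and risks**

Total step count: 21. Longest linear sequence: 18 steps (steps 1–4, 6–16 and 19–21); steps 5 and 17–18 prepare the two side branches.

Steps most likely to fail:

1. Step 9. The cycloaddition has to build the quaternary C5 between C4 and C10 and a bond at C8 next to the quaternary C9. It may be slow enough for thermal decay of the silyl trienol ether (desilylation, 1,5-hydrogen shift) to compete, and the facial selectivity may erode at the temperature required. The fallback sets out from 12 and comes back at 16; it replaces the cycloaddition by a stepwise anionic annulation (Michael-initiated ring closure). The thermodynamic potassium dienolate of 12 (KOtBu, THF, 0 °C) is alkylated at C5 by phenyl vinyl sulfone 14 at low temperature, again anti to the pseudo-axial C9 methyl, and the α-sulfonyl carbanion formed adds to C8 of the enone (6-exo-trig). If the sequence stops after the first addition, the C5-alkylated enone F1 is isolated and closed separately with KHMDS in THF to give 16.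

2. Step 6. The chiral copper complex may discriminate insufficiently between the two enantiotopic alkenes or between the two faces, and uncatalysed 1,2-addition of the Grignard reagent to the dienone carbonyl may compete with the catalysed transfer to the β-carbon next to the quaternary centre. The fallback sets out from 6 and comes back at 10; it uses a racemic, substrate-controlled addition followed by resolution. Grignard reagent 8 with catalytic CuBr·SMe2 and TMSCl in THF at −78 °C, then mild acid work-up, should give the racemic trans adduct F2. Addition of lithiated (S)-N,S-dimethyl-S-phenylsulfoximine to the ketone and chromatographic separation of the diastereomers gives the β-hydroxysulfoximine F3, and thermolysis of F3 in toluene at 110 °C returns enantiopure 10.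

3. Step 13. Fragmentation of the rigid trans-diol may be slow because no cyclic lead(IV) diester can form, which leaves time for over-oxidation of the liberated aldehydes. The fallback sets out from 19 and comes back at 21; it goes through a cis-diol that periodate cleaves readily. Dess–Martin oxidation of 19 gives the α-diketone F4; reduction with NaBH4 in methanol, both hydrides arriving from the open C6–C7 side, should give the cis-diol F5, and NaIO4 in THF/water cleaves F5 to 21.

Further compounds
F1 | step 9 | (4S,4aR,8aS)-4-{[tert-butyl(diphenyl)silyl]oxymethyl}-4,8-dimethyl-8a-[2-(phenylsulfonyl)ethyl]-4a,5,6,8a-tetrahydronaphthalen-1(4H)-one (C5-alkylated enone) | CC(C)(C)[Si](c1ccccc1)(c1ccccc1)OC[C@@]1(C)C=CC(=O)[C@]2(CCS(=O)(=O)c3ccccc3)C(C)=CCC[C@H]12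
F2 | step 6 | racemic trans-4-{[tert-butyl(diphenyl)silyl]oxymethyl}-4-methyl-5-[3-(2-methyl-1,3-dioxolan-2-yl)propyl]cyclohex-2-en-1-one (both enantiomers) | CC(C)(C)[Si](c1ccccc1)(c1ccccc1)OC[C@@]1(C)C=CC(=O)C[C@@H]1CCCC2(C)OCCO2.CC(C)(C)[Si](c1ccccc1)(c1ccccc1)OC[C@]1(C)C=CC(=O)C[C@H]1CCCC2(C)OCCO2
F3 | step 6 | β-hydroxysulfoximine from (4R,5S)-10 and (S)-N,S-dimethyl-S-phenylsulfoximine (carbinol configuration not defined) | CC(C)(C)[Si](c1ccccc1)(c1ccccc1)OC[C@@]1(C)C=CC(O)(C[S@@](=O)(=NC)c2ccccc2)C[C@@H]1CCCC2(C)OCCO2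
F4 | step 13 | 11-(tert-butyldiphenylsilyloxy)-17,19-cyclo-12,13,14,15,16-pentanorclerod-3-ene-17,19-dione | CC(C)(C)[Si](c1ccccc1)(c1ccccc1)OC[C@@]1(C)[C@H]3CC[C@@]2(C(=O)C3=O)C(C)=CCC[C@H]12
F5 | step 13 | 11-(tert-butyldiphenylsilyloxy)-17,19-cyclo-12,13,14,15,16-pentanorclerod-3-ene-17,19-diol, cis-diol with both hydroxyl groups toward the C9–C10 bridge | CC(C)(C)[Si](c1ccccc1)(c1ccccc1)OC[C@@]1(C)[C@H]3CC[C@@]2([C@@H](O)[C@H]3O)C(C)=CCC[C@H]12
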